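Amounts of target at a fixed time, set against the amount of substrate charged, are the question here: gas is held at 7.9 mM in each flask, and the substrate charge differs.

in all of them: gas 7.9 mM (held)

|  | substrate | remark | time |
|---|---|---|---|
| south-east | 0.0096 M | run made earlier |  |
| west | 0.024 M | run made earlier |  |
| oak | 0.0030 M |  | 2.0 h |
| alder | 0.010 M |  | 2.0 h |
| maple | 0.030 M |  | 2.0 h |

- south-east (time / min: target / %, substrate / %): 10.0: 0.6, 19.4; 30.0: 10.3, 15.8; 60.0: 35.6, 10.9; 80.0: 52.2, 6.8; 120: 75.2, 3.0
- west (time / min: target / %, substrate / %): 10.0: 0.7, 20.0; 30.0: 7.4, 16.8; 60.0: 25.6, 13.2; 80.0: 36.8, 9.3; 120: 59.5, 4.9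

(standard deviation of a reading: 0.5 percentage points)

* [target] at the end for oak, alder, maple, in this order
* the shape of the row from first to last (rises all the way / falls, then rises / rises, then falls / falls all the way / hardly changes)

- the analysis behind the earlier runs scatters by 0.5 percentage points, standard deviation
- at the start none of the gas is in solution
- "hardly changes" means that all values lie within two and a half points (for a concentration: within two and a half percent of the largest)

At 10.0 min the two earlier runs look alike in percent of their charge: substrate stands at 19.4 % in south-east and 20.0 % in west, target at 0.6 % and 0.7 %. By 120 min, the asked time, they have parted. Target in south-east is then higher than in west, 75.2 % against 59.5 %, a gap of 16 percentage points with a scatter of 0.5 points on each reading.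

A pseudo-first-order conversion with a fixed rate constant gives the same percent at a given time for any charge. These runs do not, so the reckoning here keeps south-east's percent as the large term and computes a correction for the charge. Dividing the gap by the difference of the charges gives 0.0109 mM⁻¹, the charge penalty: the fraction of the charge that target loses at the asked time for each mM more substrate. Two runs draw a straight line and offer no test of it, and oak and maple lie outside them.

Corrected so, the percent runs from 82.4 % in oak through 74.8 % in alder to 53.0 % in maple. Maple's charge is ten times oak's, so target still climbs: 0.00247 M, 0.00748 M, 0.0159 M. The forecast gives 0.0026 M, 0.0075 M and 0.0153 M, a row that rises all the way, and its ground reads: “There is no sign of inhibition, so the row rises”; its maple lies lower than the reckoning here.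

The flask gives 0.00247 M, 0.00753 M and 0.0154 M, a row that rises all the way, with maple lower than the reckoned 0.0159 M.

    open intermediate + second intermediate → target (k = 0.0580 M⁻¹ s⁻¹)
    partner → second intermediate (k = 4.70 × 10⁻⁴ s⁻¹)
    substrate ⇌ open intermediate (K = 3.80, k = 0.0150 s⁻¹)
    substrate ⇌ dormant form (K = 1.90, k = 3.00 × 10⁻⁴ s⁻¹)
    gas ⇌ partner, rate k5*(csat - [partner]) (kL = 0.00200 s⁻¹)

At 2.00 h maple still holds more open intermediate than oak, 25.7 % of its charge against 5.10 %. Across the span from oak to maple the charge penalty takes 29 points off the percent of target, so from oak's 82.4 % it reckons maple at 53.0 %, and maple stands at 51.4 %.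

The readings stem from a simulated flask from invented constants, noise included.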